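**Assumption:** a Prelog-selective ketoreductase that accepts pent-3-yn-2-one is taken from a commercial screening panel; Grignard, amide and alkoxide bases are used as purchased solutions.

## Retrosynthetic overview

1. The C6–allyl bond is made last, by kinetic α'-alkylation of the bicyclic vinylogous ester (allyl enters anti to the pseudo-axial C7a side chain).
2. The dioxole ring is formed second: the O–CH2–O bridge comes from the MOM ether of a 4-hydroxycyclohexane-1,3-dione (bromomethyl ether, then enol O-alkylation).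
3. The six-membered carbocycle is formed first, by intramolecular Claisen condensation of an acyclic methyl ketone/methyl ester that already carries the C7a–O and CH(CH3)CH2Ar centres.
4. The C7a/side-chain stereo pair comes from stereospecific copper-catalysed opening of a trisubstituted epoxy alcohol with 3,4,5-trimethoxybenzylmagnesium chloride; the epoxide comes from hydroxyl-directed epoxidation of an (S,E)-allylic alcohol.
5. That alcohol comes from anti-allylmagnesiation of (S)-pent-3-yn-2-ol, made by ketoreductase reduction of pent-3-yn-2-one (the only source of absolute configuration).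

## Route

Step 1
Reactants: 1 pent-3-yn-2-one
Product: 2 (2S)-pent-3-yn-2-ol
Conditions: ketoreductase (Prelog-selective, NADPH-dependent), NADP+ (cat.), i-PrOH (10% v/v), phosphate buffer pH 7, 30 °C
Reagents that add atoms: none
Why: Enzymatic asymmetric ketone reduction (ketoreductase with isopropanol-coupled cofactor recycling) delivers hydride to one face of the prochiral methyl alkynyl ketone, setting the first stereocentre as the (S)-carbinol in high ee.

Step 2
Reactants: 2 (2S)-pent-3-yn-2-ol; 3 allylmagnesium bromide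
Product: 5 (2S,3E)-3-(prop-2-en-1-yl)pent-3-en-2-ol, via cyclic alkenylmagnesium alkoxide 4 (not isolated)
Conditions: 3 (3 equiv), Et2O/THF, reflux; then aq NH4Cl, 0 °C
Reagents that add atoms: none
Why: Hydroxyl-assisted anti-carbomagnesiation places allyl on the alkyne carbon next to the carbinol and magnesium on the distal carbon in a five-membered chelate, so protonolysis gives the alkene with the ethylidene methyl trans to the carbinol, and the carbinol centre is untouched.

Step 3
Reactants: 5 (2S,3E)-3-(prop-2-en-1-yl)pent-3-en-2-ol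
Product: 6 (1S)-1-[(2S,3S)-3-methyl-2-(prop-2-en-1-yl)oxiran-2-yl]ethan-1-ol
Conditions: VO(acac)2 (2 mol %), t-BuOOH (1.5 equiv, decane), CH2Cl2, 0 °C → rt; chromatography
Reagents that add atoms: tert-butyl hydroperoxide, CC(C)(C)OO
Why: In this hydroxyl-directed vanadium-catalysed epoxidation, A(1,2) strain between the carbinol methyl and the geminal allyl group enforces the erythro epoxy alcohol, so the (S)-carbinol fixes both epoxide carbons as (2S,3S), and only the allylic alkene reacts.

Step 4
Reactants: 7 5-(chloromethyl)-1,2,3-trimethoxybenzene (3,4,5-trimethoxybenzyl chloride)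
Product: 8 (3,4,5-trimethoxybenzyl)magnesium chloride (titrated THF solution)
Conditions: Mg turnings (I2-activated), THF, 0 °C, slow addition
Reagents that add atoms: magnesium, [Mg]
Why: Grignard formation by oxidative insertion of magnesium into the benzylic C–Cl bond, with low temperature and slow addition to suppress Wurtz coupling.

Step 5
Reactants: 6 (1S)-1-[(2S,3S)-3-methyl-2-(prop-2-en-1-yl)oxiran-2-yl]ethan-1-ol; 8 (3,4,5-trimethoxybenzyl)magnesium chloride
Product: 9 (2S,3R)-3-[(2S)-1-(3,4,5-trimethoxyphenyl)propan-2-yl]hex-5-ene-2,3-diol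
Conditions: 8 (3 equiv), CuI (10 mol %), THF, −30 → 0 °C; aq NH4Cl
Reagents that add atoms: none
Why: Copper-catalysed SN2 epoxide opening occurs at the CH(CH3) carbon because the other epoxide carbon is fully substituted, so inversion there sets the (S)-CH(CH3)CH2Ar centre while the tertiary C–O centre is retained.

Step 6
Reactants: 9 (2S,3R)-3-[(2S)-1-(3,4,5-trimethoxyphenyl)propan-2-yl]hex-5-ene-2,3-diol
Product: 10 (3R)-3-hydroxy-3-[(2S)-1-(3,4,5-trimethoxyphenyl)propan-2-yl]hex-5-en-2-one
Conditions: Dess–Martin periodinane (1.3 equiv), CH2Cl2, 0 °C → rt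
Reagents that add atoms: none
Why: Dess–Martin oxidation converts only the secondary alcohol (the tertiary one cannot be oxidised), removing the now redundant carbinol centre and leaving a methyl ketone with no α-hydrogen on the stereogenic side.

Step 7
Reactants: 10 (3R)-3-hydroxy-3-[(2S)-1-(3,4,5-trimethoxyphenyl)propan-2-yl]hex-5-en-2-one
Product: 11 (3R)-3-(methoxymethoxy)-3-[(2S)-1-(3,4,5-trimethoxyphenyl)propan-2-yl]hex-5-en-2-one
Conditions: MOMCl (6 equiv), i-Pr2NEt (8 equiv), NaI (cat.), ClCH2CH2Cl, 60 °C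
Reagents that add atoms: chloromethyl methyl ether, COCCl
Why: O-alkylation of the tertiary alcohol by the oxocarbenium-like (iodo)methyl ether under forcing conditions gives the MOM ether, which protects the alcohol and already carries the future O–CH2–O carbon.

Step 8
Reactants: 11 (3R)-3-(methoxymethoxy)-3-[(2S)-1-(3,4,5-trimethoxyphenyl)propan-2-yl]hex-5-en-2-one
Product: 13 (3R)-6-hydroxy-3-(methoxymethoxy)-3-[(2S)-1-(3,4,5-trimethoxyphenyl)propan-2-yl]hexan-2-one, via pinacol boronate 12 (not isolated)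
Conditions: HBpin (1.5 equiv), RhCl(PPh3)3 (2 mol %), THF, rt; then 30% H2O2, aq NaOH, 0 °C
Reagents that add atoms: hydrogen peroxide, OO
Why: Rhodium-catalysed anti-Markovnikov hydroboration takes the terminal alkene in preference to the ketone, and oxidation of the C–B bond gives the primary alcohol without touching any stereocentre.

Step 9
Reactants: 13 (3R)-6-hydroxy-3-(methoxymethoxy)-3-[(2S)-1-(3,4,5-trimethoxyphenyl)propan-2-yl]hexan-2-one
Product: 14 (4R,5S)-4-acetyl-4-(methoxymethoxy)-5-methyl-6-(3,4,5-trimethoxyphenyl)hexanoic acid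
Conditions: TEMPO (20 mol %), PhI(OAc)2 (2.5 equiv), MeCN/H2O 1:1, rt
Reagents that add atoms: water, O
Why: Oxoammonium-mediated (TEMPO) oxidation takes the primary alcohol through the aldehyde hydrate to the acid under near-neutral conditions that spare the MOM ether, the ketone and the electron-rich arene.

Step 10
Reactants: 14 (4R,5S)-4-acetyl-4-(methoxymethoxy)-5-methyl-6-(3,4,5-trimethoxyphenyl)hexanoic acid
Product: 15 methyl (4R,5S)-4-acetyl-4-(methoxymethoxy)-5-methyl-6-(3,4,5-trimethoxyphenyl)hexanoate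
Conditions: MeI, K2CO3, DMF, rt
Reagents that add atoms: iodomethane, CI
Why: SN2 O-methylation of the carboxylate gives the ester, and carbonate is too weak to enolise the ketone.

Step 11
Reactants: 15 methyl (4R,5S)-4-acetyl-4-(methoxymethoxy)-5-methyl-6-(3,4,5-trimethoxyphenyl)hexanoate
Product: 16 (4R)-4-(methoxymethoxy)-4-[(2S)-1-(3,4,5-trimethoxyphenyl)propan-2-yl]cyclohexane-1,3-dione
Conditions: KOt-Bu (2.2 equiv), THF, 0 °C → rt; then cold 1 M HCl to pH 3
Reagents that add atoms: none
Why: In this intramolecular Claisen (Dieckmann-type) condensation the methyl ketone can enolise only at its methyl group, which closes the six-membered ring onto the ester, and deprotonation of the resulting 1,3-dione drives the reaction; no stereocentre is involved.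

Step 12
Reactants: 16 (4R)-4-(methoxymethoxy)-4-[(2S)-1-(3,4,5-trimethoxyphenyl)propan-2-yl]cyclohexane-1,3-dione
Product: 18 (7aR)-7a-[(2S)-1-(3,4,5-trimethoxyphenyl)propan-2-yl]-7,7a-dihydro-1,3-benzodioxol-5(6H)-one, via bromomethyl ether 17 (not isolated)
Conditions: Me2BBr (2.2 equiv), CH2Cl2, −78 °C; then i-Pr2NEt (5 equiv), −78 → 0 °C
Reagents that add atoms: none
Why: Boron-bromide cleavage of the MOM ether stops at the bromomethyl ether, and intramolecular O-alkylation of the dione enolate (5-exo-tet) can only use the oxygen next to the quaternary carbon, which fixes the vinylogous ester regiochemistry (C-alkylation would be a disfavoured 5-enolendo closure).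

Step 13
Reactants: 18 (7aR)-7a-[(2S)-1-(3,4,5-trimethoxyphenyl)propan-2-yl]-7,7a-dihydro-1,3-benzodioxol-5(6H)-one; 19 allyl bromide (3-bromoprop-1-ene)
Product: 21 (6R,7aR)-6-(prop-2-en-1-yl)-7a-[(2S)-1-(3,4,5-trimethoxyphenyl)propan-2-yl]-7,7a-dihydro-1,3-benzodioxol-5(6H)-one (target), via lithium enolate 20 (not isolated)
Conditions: LiN(i-Pr)2 (1.1 equiv), THF, −78 °C; then 19 (1.5 equiv), DMPU, −78 → −40 °C
Reagents that add atoms: none
Why: Stork–Danheiser kinetic α'-alkylation of the vinylogous ester enolate occurs anti to the pseudo-axial C7a side chain, giving the 6R (allyl trans to side chain, equatorial) isomer, which is also the thermodynamic epimer, so any cis material converges on brief DBU equilibration.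

## Compound list

1 | pent-3-yn-2-one | CC#CC(C)=O | starting material
2 | (2S)-pent-3-yn-2-ol | C[C@H](O)C#CC | intermediate
3 | allylmagnesium bromide | C=CC[Mg]Br | starting material
4 | (5S)-3,5-dimethyl-4-(prop-2-en-1-yl)-2,5-dihydro-1,2-oxamagnesole (cyclic alkenylmagnesium alkoxide) | C[C@@H]1O[Mg]C(C)=C1CC=C | intermediate
5 | (2S,3E)-3-(prop-2-en-1-yl)pent-3-en-2-ol | C/C=C(\CC=C)/[C@H](C)O | intermediate
6 | (1S)-1-[(2S,3S)-3-methyl-2-(prop-2-en-1-yl)oxiran-2-yl]ethan-1-ol | C[C@H](O)[C@]1(CC=C)O[C@H]1C | intermediate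
7 | 5-(chloromethyl)-1,2,3-trimethoxybenzene | COc1cc(CCl)cc(OC)c1OC | starting material
8 | (3,4,5-trimethoxybenzyl)magnesium chloride | COc1cc(C[Mg]Cl)cc(OC)c1OC | intermediate
9 | (2S,3R)-3-[(2S)-1-(3,4,5-trimethoxyphenyl)propan-2-yl]hex-5-ene-2,3-diol | C[C@H](O)[C@@](O)(CC=C)[C@@H](C)Cc1cc(OC)c(OC)c(OC)c1 | intermediate
10 | (3R)-3-hydroxy-3-[(2S)-1-(3,4,5-trimethoxyphenyl)propan-2-yl]hex-5-en-2-one | CC(=O)[C@@](O)(CC=C)[C@@H](C)Cc1cc(OC)c(OC)c(OC)c1 | intermediate
11 | (3R)-3-(methoxymethoxy)-3-[(2S)-1-(3,4,5-trimethoxyphenyl)propan-2-yl]hex-5-en-2-one | CC(=O)[C@@](OCOC)(CC=C)[C@@H](C)Cc1cc(OC)c(OC)c(OC)c1 | intermediate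
12 | (3R)-3-(methoxymethoxy)-6-(4,4,5,5-tetramethyl-1,3,2-dioxaborolan-2-yl)-3-[(2S)-1-(3,4,5-trimethoxyphenyl)propan-2-yl]hexan-2-one | CC(=O)[C@@](OCOC)(CCCB1OC(C)(C)C(C)(C)O1)[C@@H](C)Cc1cc(OC)c(OC)c(OC)c1 | intermediate
13 | (3R)-6-hydroxy-3-(methoxymethoxy)-3-[(2S)-1-(3,4,5-trimethoxyphenyl)propan-2-yl]hexan-2-one | CC(=O)[C@@](OCOC)(CCCO)[C@@H](C)Cc1cc(OC)c(OC)c(OC)c1 | intermediate
14 | (4R,5S)-4-acetyl-4-(methoxymethoxy)-5-methyl-6-(3,4,5-trimethoxyphenyl)hexanoic acid | CC(=O)[C@@](OCOC)(CCC(=O)O)[C@@H](C)Cc1cc(OC)c(OC)c(OC)c1 | intermediate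
15 | methyl (4R,5S)-4-acetyl-4-(methoxymethoxy)-5-methyl-6-(3,4,5-trimethoxyphenyl)hexanoate | CC(=O)[C@@](OCOC)(CCC(=O)OC)[C@@H](C)Cc1cc(OC)c(OC)c(OC)c1 | intermediate
16 | (4R)-4-(methoxymethoxy)-4-[(2S)-1-(3,4,5-trimethoxyphenyl)propan-2-yl]cyclohexane-1,3-dione | O=C1CC(=O)[C@](OCOC)([C@@H](C)Cc2cc(OC)c(OC)c(OC)c2)CC1 | intermediate
17 | (4R)-4-(bromomethoxy)-4-[(2S)-1-(3,4,5-trimethoxyphenyl)propan-2-yl]cyclohexane-1,3-dione | O=C1CC(=O)[C@](OCBr)([C@@H](C)Cc2cc(OC)c(OC)c(OC)c2)CC1 | intermediate
18 | (7aR)-7a-[(2S)-1-(3,4,5-trimethoxyphenyl)propan-2-yl]-7,7a-dihydro-1,3-benzodioxol-5(6H)-one | O=C1CC[C@]2([C@@H](C)Cc3cc(OC)c(OC)c(OC)c3)OCOC2=C1 | intermediate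
19 | allyl bromide (3-bromoprop-1-ene) | C=CCBr | starting material
20 | lithium (7aR)-7a-[(2S)-1-(3,4,5-trimethoxyphenyl)propan-2-yl]-7,7a-dihydro-1,3-benzodioxol-5-olate | [Li]OC1=CC[C@]2([C@@H](C)Cc3cc(OC)c(OC)c(OC)c3)OCOC2=C1 | intermediate
21 | (6R,7aR)-6-(prop-2-en-1-yl)-7a-[(2S)-1-(3,4,5-trimethoxyphenyl)propan-2-yl]-7,7a-dihydro-1,3-benzodioxol-5(6H)-one | C=CC[C@@H]1C[C@]2([C@@H](C)Cc3cc(OC)c(OC)c(OC)c3)OCOC2=CC1=O | target

## Summary

Total step count: 13.
Longest linear sequence: 12 steps (steps 1–3 and 5–13, from pent-3-yn-2-one 1 to target 21); step 4 is a one-step side branch.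

Steps most likely to fail, each with a fallback:

**Step 5 (benzyl Grignard opening of the trisubstituted epoxide).** The risks are Wurtz dimer, halohydrin formation or Lewis-acid rearrangement. The fallback sets out from 6 and 7 and introduces the benzylic carbon as a sulfone-stabilised anion. Compound 7 and PhSO2Na in DMF give 1,2,3-trimethoxy-5-[(phenylsulfonyl)methyl]benzene F2. Its lithio derivative (n-BuLi, 2.2 equiv, THF/DMPU, −78 °C → rt) opens 6 at the same CH(CH3) carbon with inversion to give (2S,3R)-3-[(1RS,2R)-1-(phenylsulfonyl)-1-(3,4,5-trimethoxyphenyl)propan-2-yl]hex-5-ene-2,3-diol F3. Reductive desulfonylation (Mg, MeOH) then comes back to the route at 9.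

**Step 12 (closure of the dioxole ring).** The risks are intermolecular alkylation or loss of the one-carbon unit. The fallback sets out from 16 and installs the bridge on a dianion. Acidic removal of the MOM group (2 M HCl, MeOH, 40 °C) gives (4R)-4-hydroxy-4-[(2S)-1-(3,4,5-trimethoxyphenyl)propan-2-yl]cyclohexane-1,3-dione F4. NaH (2.2 equiv) in DMF forms the alkoxide–enolate dianion; its more basic tertiary alkoxide attacks BrCH2Cl first, and the neighbouring enolate oxygen then closes the five-membered ring, coming back to the route at 18.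

**Step 2 (anti-allylmagnesiation of a secondary, internal propargylic alcohol).** The risks are slow addition or regio- and stereoisomer mixtures. The fallback sets out from 2 and builds the alkene by hydroxyl-directed trans-hydrostannation. Bu3SnH with [(C5Me5)RuCl]4 (cat.) in CH2Cl2 gives (2S,3Z)-3-(tributylstannyl)pent-3-en-2-ol F1, with tin on the carbon next to the carbinol and hydrogen delivered anti. Stille coupling of F1 with allyl bromide 19 (Pd(PPh3)4, CuI, DMF) replaces tin by allyl with retention of geometry and comes back to the route at 5.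

## Further compounds

F1 | step 2 | (2S,3Z)-3-(tributylstannyl)pent-3-en-2-ol | C/C=C(\[Sn](CCCC)(CCCC)CCCC)/[C@H](C)O
F2 | step 5 | 1,2,3-trimethoxy-5-[(phenylsulfonyl)methyl]benzene | COc1cc(CS(=O)(=O)c2ccccc2)cc(OC)c1OC
F3 | step 5 | (2S,3R)-3-[(1RS,2R)-1-(phenylsulfonyl)-1-(3,4,5-trimethoxyphenyl)propan-2-yl]hex-5-ene-2,3-diol | C[C@H](O)[C@@](O)(CC=C)[C@@H](C)C(c1cc(OC)c(OC)c(OC)c1)S(=O)(=O)c1ccccc1
F4 | step 12 | (4R)-4-hydroxy-4-[(2S)-1-(3,4,5-trimethoxyphenyl)propan-2-yl]cyclohexane-1,3-dione | O=C1CC(=O)[C@](O)([C@@H](C)Cc2cc(OC)c(OC)c(OC)c2)CC1
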